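Assumption: the C6–C5 biaryl bond has only two ortho substituents (O7 of unit 1 and C4a of unit 2), so the axis is taken to rotate freely and carries no stereodescriptor. Flavan numbering is used throughout; unit 1 is the flavan bonded through C6, unit 2 the flavan bonded through C5.

## Structural features

The target consists of two identical (2R,3S)-2,3-trans-flavan-3-ol units, each carrying a catechol ring B on C2, a hydroxyl on C3 and a ring A that is oxygenated at C7 and C8 but not at C5. A single aryl–aryl bond joins C6 of unit 1 to C5 of unit 2, so the molecule has no symmetry element and the two rings A differ only in which C–H is replaced. In each unit ring C is a dihydropyran fused to ring A along C4a–C8a, and its two stereocentres, the benzylic C2 (bonded to O1 and ring B) and the carbinol C3, are adjacent and trans; the two pairs are too far apart to control one another. The ten free hydroxyls sit on four electron-rich ortho-dioxygenated arenes (two catechols and two 7,8-dihydroxy rings A) that oxidise readily, above all in base. The C2–O1 bond is a benzylic ether of an electron-rich arene, so acid can ionise it (epimerisation at C2) and over-reduction can cleave it. The real difficulties are the regiochemistry of the unsymmetrical biaryl bond between two look-alike rings, the absolute control of four stereocentres at two remote sites, and a ring closure that does not disturb C2. The plan rests on the position of C8a: this carbon carries O1 as an aryl ether and is flanked by the oxygen-bearing C8 and by C4a in each ring A, so it can be carried as a C–Br bond taken from an ortho-brominated hydroxybenzaldehyde, and each ring C can then be shut by bonding a ready-made C2 alkoxide to C8a while the C2–O and C3–O bonds stay intact.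

## Logic of the disconnections

**24 from 23.** The ten O–CH2Ph bonds are cut. Every hydroxyl is either oxidation-prone or incompatible with the bases and organometallic reagents used earlier, so all are carried as one kind of ether that is removed in a single neutral reductive operation. The gain is a fully protected, lipophilic penultimate compound. The demand is a debenzylation that spares the benzylic C2–O1 bonds.

**23 from 22.** Both O1–C8a bonds are cut. Cutting on the aryl side of O1 removes both rings C and leaves each C2/C3 pair in an open chain where acyclic stereocontrol applies. The forward step must couple a secondary benzylic alkoxide with a hindered, electron-rich aryl bromide twice in one molecule, with the C2 hydroxyls as the only free oxygens.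

**22 from 21.** The two C2–H bonds are cut, tracing the alcohols to aryl ketones. The C3 benzyloxy group next to each carbonyl can direct hydride delivery through a chelate, which gives the anti relation that becomes 2,3-trans. Two stereocentres disappear. The demand is high anti selectivity in both arms without epimerising C3.

**21 from 18 and 19 (through 20).** Both C2–C1' bonds to ring B are cut. Ring B is the same simple aryl nucleophile twice, so two molecules of 19 are built in, and an N-methoxy-N-methylamide stops cleanly at the ketone. The demand is an arylmetal that adds to the amide but does not exchange with the C8a bromides.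

**18 from 17.** The two acyl–nitrogen bonds to the auxiliary are cut. The auxiliary is exchanged for the amide needed in the ketone synthesis. The demand is attack at the exocyclic carbonyl without enolisation at C3.

**17 from 11 and 15 (through 16).** Both C3–C4 bonds are cut. C4 is benzylic and serves as the electrophile, and C3 arrives as a chiral glycolate enolate with O3 already benzylated; two molecules of 15 are built into one molecule of 11. That benzyl ether later blocks five-membered ring closure and acts as the chelating group in the reduction. The gain is a simple biaryl bis-electrophile and one small chiral reagent used twice. The demand is a face-selective double alkylation at two unequally hindered benzylic carbons.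

**15 from 12 and 13.** The N–acyl bond is cut, which leads to 12 and 13, both commercial.

**11 from 10 from 9.** The benzylic C–Br bonds and then the benzylic C–H bonds are traced back to formyl groups. The aldehyde level is kept through the biaryl stage because it activates the C–I bond for coupling and tolerates ether cleavage. The demand is neutral bromination that spares benzyl ethers.

**9 from 8 from 7.** Four O–benzyl bonds are exchanged for two O–methyl bonds and two free phenols. Doing the methyl-to-benzyl exchange on the biaryl means it is done once for both rings. The demand is an ether cleavage that tolerates formyl groups and aryl bromides, and a benzylation that captures the open hydroxy aldehyde.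

**7 from 5 (through 6) and 2.** The C6–C5 biaryl bond, the only bond between the units, is cut. Both halves then derive from one starting material. The demand is a cross-coupling at C–I that leaves both C8a–Br bonds untouched.

**5 from 4 from 3 from 1, and 2 from 1.** The C–B and C–I bonds are cut. The regiochemistry of iodination is switched by the state of O8: the free phenol directs para (future C5 of unit 2), while its acetate hands control to the methoxy group (future C6 of unit 1). The demand is clean regiocontrol in both directions.

## Other disconnections considered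

Alternative 1: The cut is made at both C2–C1' bonds to ring B, which turns each C2/C3 pair into a trans-dioxolane derived from (2R,3R)-tartaric acid A4. In the forward step a nickel catalyst working at the cathode (for example NiBr2(dme) with 2,2'-bipyridine) reduces both N-acyloxyphthalimide esters of A1; loss of CO2 gives dioxolanyl radicals at C2, which are captured by aryl–nickel species formed from the aryl iodide A2 to give the bis-dioxolane A3. In its favour, C3 comes from the chiral pool without an auxiliary, ring B is attached last and could be varied, and C8a carries its oxygen from the start, so no halogen has to survive a cross-coupling; on chirality economy and ring B modularity this plan is better than the chosen one. Against it, the C2 radical is planar, so C2 is set only by the preference for arylation trans to the C3 substituent, and two radical couplings must both succeed on one molecule against reduction or dimerisation of the radical. In A3 the benzylic oxygen has the configuration opposite to the one required at C2, so each ring C must later be closed by the C8a phenol displacing at C2 with inversion, on a carbon that ionises easily and sits next to a C3 oxygen. In comparison, both plans need the same unsymmetrical biaryl and are equal on that structural point. Mechanistically the chosen plan forms O1 at an sp2 carbon and never touches C2 or C3, whereas this one makes C2 by substrate control and then inverts it. Step counts should be similar, because acetal and ether removal and an inverting cyclisation follow A3.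

Alternative 2: The cut removes O1–C2 and C3–C4 in both units and leads to the bis(salicylaldehyde) A5 and two molecules of the cinnamaldehyde A6. In the forward step a chiral secondary amine converts A6 into an iminium ion, each C8a phenol of A5 adds to its β-carbon, the enamine closes onto the neighbouring formyl group and water is lost, giving the bis(2-aryl-2H-chromene-3-carbaldehyde) A7. In its favour, the step is catalytic and enantioselective and forms four skeletal bonds, both rings C and both C2 centres in one operation, with no halogen at C8a and no auxiliary; on bond economy and convergence it is better than the chosen plan. Against it, A7 carries a formyl carbon on C3 that the target does not have, so that carbon must be excised and replaced by hydroxyl and the C3=C4 bond reduced. C3 would then be set late, next to a C2 centre that can be lost by ring opening of the chromene or by enolisation of a 3-ketone, and hydride reduction of such ketones is expected to favour the cis alcohol, not the trans one needed. The phenols of A5 are flanked by a benzyloxy group and one formyl group is hindered by the biaryl, which makes them poor partners. In comparison, the biaryl problem is the same in both plans (equal). Mechanistically the chosen plan fixes C3 first by auxiliary control and C2 by chelation, both reagent-controlled in an open chain. In steps, this plan is shorter up to the ring system and longer after it, with no net saving expected.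

Alternative 3: The cut is the C8a–C4a bond of unit 2, so ring A of unit 2 is built last from the cyclobutenone A8, which already carries a complete unit 1. In the forward step heating opens A8 (4π) to a dienylketene; the ketene carbon closes (6π) onto the alkene terminus and tautomerisation gives the biaryl phenol A9, with a free C8a hydroxyl and the acetonide side chain on C4a. In its favour, the regiochemistry of the unsymmetrical biaryl is written into the connectivity of A8, so no cross-coupling between two similar rings and no halogen chemoselectivity is needed; on this point it is better than the chosen plan. The step needs no reagent and delivers the phenol exactly where ring closure needs it. Against it, the plan is linear, since a complete protected unit 1 must pass through the construction of a sensitive cyclobutenone. The trans-dioxolane of A9 again has a benzylic oxygen of the opposite configuration, so ring C of unit 2 must be closed with inversion at C2, and the two units are made by unrelated chemistry, so no operation can be run pairwise. In comparison, structure favours this alternative for biaryl control. Mechanistically a thermal pericyclic cascade and a copper-catalysed etherification are both sound closures. In step economy the chosen plan is better, because every step after the biaryl coupling acts on both units at once.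

Key step: step 15

## Route

Step 1
Reactants: 1 2-bromoisovanillin (2-bromo-3-hydroxy-4-methoxybenzaldehyde)
Product: 2 2-bromo-3-hydroxy-6-iodo-4-methoxybenzaldehyde
Conditions: NIS, TsOH·H2O (cat.), MeCN, 0 °C → rt
Reagents that add atoms: N-iodosuccinimide, O=C1CCC(=O)N1I
Why: Electrophilic aromatic iodination of a phenol; the free hydroxyl is the strongest donor and both its ortho positions are occupied (Br, OMe), so iodine should enter para at C6, while the methoxy group is conjugated with the para formyl group and activates C5 only weakly.

Step 2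
Reactants: 1 2-bromoisovanillin
Product: 3 2-bromo-3-formyl-6-methoxyphenyl acetate
Conditions: Ac2O, pyridine, DMAP (cat.), CH2Cl2, rt
Reagents that add atoms: acetic anhydride, CC(=O)OC(C)=O
Why: Nucleophile-catalysed O-acetylation of the phenol; the ester turns this oxygen from the dominant donor into a weak one, which reverses the regiochemistry of the next iodination.

Step 3
Reactants: 3 2-bromo-3-formyl-6-methoxyphenyl acetate
Product: 4 2-bromo-3-formyl-5-iodo-6-methoxyphenyl acetate
Conditions: NIS, CF3CO2H, TfOH (cat.), 0 °C → rt
Reagents that add atoms: N-iodosuccinimide, O=C1CCC(=O)N1I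
Why: Acid-activated electrophilic iodination; with the phenol acylated the methoxy group directs, its para position is the formyl-bearing carbon, so substitution should occur at its free ortho position, which is also meta to the formyl group and para to bromine, as in the ring iodination of 4-methoxybenzaldehyde.

Step 4
Reactants: 4 2-bromo-3-formyl-5-iodo-6-methoxyphenyl acetate
Product: 5 2-bromo-3-formyl-6-methoxy-5-(4,4,5,5-tetramethyl-1,3,2-dioxaborolan-2-yl)phenyl acetate
Conditions: B2pin2, PdCl2(dppf), KOAc, 1,4-dioxane, 80 °C
Reagents that add atoms: bis(pinacolato)diboron, CC1(C)OB(OC1(C)C)B1OC(C)(C)C(C)(C)O1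
Why: Miyaura borylation; zerovalent palladium inserts into the C–I bond much faster than into the C–Br bond flanked by two ortho substituents, and KOAc is too weak a base to start a Suzuki coupling or to cleave the acetate.

Step 5
Reactants: 5 2-bromo-3-formyl-6-methoxy-5-(4,4,5,5-tetramethyl-1,3,2-dioxaborolan-2-yl)phenyl acetate; 2 2-bromo-3-hydroxy-6-iodo-4-methoxybenzaldehyde
Product: 7 3,4'-dibromo-3',4-dihydroxy-2',5-dimethoxybiphenyl-2,5'-dicarbaldehyde, via phenol boronate 6 (not isolated)
Conditions: K2CO3, 1,4-dioxane/H2O, 40 °C; then 2, Pd(PPh3)4, 70 °C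
Reagents that add atoms: none
Why: Carbonate first hydrolyses the aryl acetate, then Suzuki–Miyaura coupling joins the boron-bearing carbon (future C6 of unit 1) to the iodine-bearing carbon (future C5 of unit 2); as phenoxides both rings are electron-rich and each C–Br bond is ortho to O– and doubly flanked, so oxidative addition should stay at the C–I bond next to the formyl group.

Step 6
Reactants: 7 3,4'-dibromo-3',4-dihydroxy-2',5-dimethoxybiphenyl-2,5'-dicarbaldehyde
Product: 8 3,4'-dibromo-2',3',4,5-tetrahydroxybiphenyl-2,5'-dicarbaldehyde
Conditions: BBr3, CH2Cl2, −78 °C → rt; H2O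
Reagents that add atoms: none
Why: Lewis-acid cleavage of aryl methyl ethers (bromide attacks the methyl group of the boron-bound ether by SN2); formyl groups and aryl bromides are inert, and the tetraphenol, which may sit partly as the lactol between the 2'-hydroxyl and the 2-formyl group, is used crude.

Step 7
Reactants: 8 3,4'-dibromo-2',3',4,5-tetrahydroxybiphenyl-2,5'-dicarbaldehyde
Product: 9 2',3',4,5-tetrakis(benzyloxy)-3,4'-dibromobiphenyl-2,5'-dicarbaldehyde
Conditions: BnBr (5 equiv), K2CO3, DMF, 50 °C, argon
Reagents that add atoms: benzyl bromide, BrCc1ccccc1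
Why: Williamson ether synthesis with four benzyl groups taken up; phenoxide alkylation is irreversible and drains the lactol–hydroxy aldehyde equilibrium, so all four oxygens should end as benzyl ethers with both formyl groups free, and exclusion of air protects the catecholates.

Step 8
Reactants: 9 2',3',4,5-tetrakis(benzyloxy)-3,4'-dibromobiphenyl-2,5'-dicarbaldehyde
Product: 10 [2',3',4,5-tetrakis(benzyloxy)-3,4'-dibromobiphenyl-2,5'-diyl]dimethanol
Conditions: NaBH4, THF/MeOH, 0 °C
Reagents that add atoms: none
Why: Borohydride reduction of both aryl aldehydes to benzylic alcohols; aryl bromides and benzyl ethers are not affected.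

Step 9
Reactants: 10 [2',3',4,5-tetrakis(benzyloxy)-3,4'-dibromobiphenyl-2,5'-diyl]dimethanol
Product: 11 2',3',4,5-tetrakis(benzyloxy)-3,4'-dibromo-2,5'-bis(bromomethyl)biphenyl
Conditions: CBr4 (2.5 equiv), PPh3 (2.5 equiv), CH2Cl2, 0 °C
Reagents that add atoms: carbon tetrabromide, BrC(Br)(Br)Br
Why: Appel reaction; bromide displaces the alkoxyphosphonium groups at the primary benzylic carbons under neutral conditions that spare the benzyl ethers, and the electron-rich dibromide is used at once.

Step 10
Reactants: 12 (R)-4-benzyloxazolidin-2-one; 13 benzyloxyacetyl chloride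
Product: 15 (R)-4-benzyl-3-[2-(benzyloxy)acetyl]oxazolidin-2-one, via lithium oxazolidinide 14 (not isolated)
Conditions: n-BuLi, THF, −78 °C; then 13, −78 → 0 °C
Reagents that add atoms: none
Why: N-acylation of the lithiated oxazolidinone by the acid chloride gives the glycolate imide; the stereocentre of the auxiliary is not involved.

Step 11
Reactants: 15 (R)-4-benzyl-3-[2-(benzyloxy)acetyl]oxazolidin-2-one (two molecules per molecule of 11 are built in); 11 2',3',4,5-tetrakis(benzyloxy)-3,4'-dibromo-2,5'-bis(bromomethyl)biphenyl
Product: 17 (4R,4'R)-3,3'-{[2',3',4,5-tetrakis(benzyloxy)-3,4'-dibromobiphenyl-2,5'-diyl]bis[(2S)-2-(benzyloxy)-1-oxopropane-3,1-diyl]}bis(4-benzyloxazolidin-2-one), via sodium Z-enolate 16 (not isolated)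
Conditions: 15 (3 equiv), NaHMDS (3 equiv), THF, −78 °C; then 11 (1 equiv), −78 → −40 °C
Reagents that add atoms: (R)-4-benzyl-3-[2-(benzyloxy)acetyl]oxazolidin-2-one (second molecule of 15), O=C1N(C(=O)COCc2ccccc2)[C@H](Cc2ccccc2)CO1
Why: Evans asymmetric alkylation run at both benzylic bromides, so one molecule of 11 takes up two molecules of the enolate of 15 and loses two bromides; the sodium-chelated Z-enolate reacts on the face opposite the C4 benzyl group of the (R)-auxiliary by SN2, which sets both future C3 centres as S. Excess enolate drives the second alkylation at the more hindered, doubly ortho-substituted CH2Br of unit 2.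

Step 12
Reactants: 17 bis-imide (4R,4'R)-3,3'-{[2',3',4,5-tetrakis(benzyloxy)-3,4'-dibromobiphenyl-2,5'-diyl]bis[(2S)-2-(benzyloxy)-1-oxopropane-3,1-diyl]}bis(4-benzyloxazolidin-2-one)
Product: 18 (2S,2'S)-3,3'-[2',3',4,5-tetrakis(benzyloxy)-3,4'-dibromobiphenyl-2,5'-diyl]bis[2-(benzyloxy)-N-methoxy-N-methylpropanamide]
Conditions: MeNH(OMe)·HCl (6 equiv), AlMe3 (6 equiv), CH2Cl2, −15 → 0 °C; aq. HCl
Reagents that add atoms: N,O-dimethylhydroxylamine hydrochloride, CNOC.Cl
Why: Weinreb amide formation by aluminium amide aminolysis at both exocyclic imide carbonyls; the auxiliary is released and the non-basic reagent does not enolise the alpha-benzyloxy centre.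

Step 13
Reactants: 18 (2S,2'S)-3,3'-[2',3',4,5-tetrakis(benzyloxy)-3,4'-dibromobiphenyl-2,5'-diyl]bis[2-(benzyloxy)-N-methoxy-N-methylpropanamide]; 19 4-bromo-1,2-bis(benzyloxy)benzene (two molecules per molecule of 18 are built in)
Product: 21 (2S,2'S)-3,3'-[2',3',4,5-tetrakis(benzyloxy)-3,4'-dibromobiphenyl-2,5'-diyl]bis{2-(benzyloxy)-1-[3,4-bis(benzyloxy)phenyl]propan-1-one}, via aryl Grignard reagent 20 (not isolated)
Conditions: 19 (3 equiv), Mg, THF, rt; then 18 (1 equiv), THF, 0 °C; aq. NH4Cl
Reagents that add atoms: 4-bromo-1,2-bis(benzyloxy)benzene (second molecule of 19), Brc1ccc(OCc2ccccc2)c(OCc2ccccc2)c1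
Why: Grignard addition to both Weinreb amides, each taking up one molecule of 20, stops at the magnesium-chelated tetrahedral intermediates, which release the aryl ketones on work-up. An arylmagnesium bromide, unlike an aryllithium, should not exchange with the C8a–Br bonds.

Step 14
Reactants: 21 (2S,2'S)-3,3'-[2',3',4,5-tetrakis(benzyloxy)-3,4'-dibromobiphenyl-2,5'-diyl]bis{2-(benzyloxy)-1-[3,4-bis(benzyloxy)phenyl]propan-1-one}
Product: 22 (1R,1'R,2S,2'S)-3,3'-[2',3',4,5-tetrakis(benzyloxy)-3,4'-dibromobiphenyl-2,5'-diyl]bis{2-(benzyloxy)-1-[3,4-bis(benzyloxy)phenyl]propan-1-ol}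
Conditions: Zn(BH4)2, Et2O/CH2Cl2, −30 → 0 °C
Reagents that add atoms: none
Why: Chelation-controlled (Cram-chelate) ketone reduction; zinc bridges the carbonyl oxygen and the C3 benzyloxy oxygen and hydride enters from the side of the C3 hydrogen, which should give the anti (1R,2S) alcohol in each arm and so sets both future C2 centres.

Step 15
Reactants: 22 biaryl dibromide bis[(1R,2S)-anti-2-benzyloxy-1-ol]
Product: 23 decabenzyl ether of the target: (2R,3S)-3,7,8-tris(benzyloxy)-2-[3,4-bis(benzyloxy)phenyl]-6-{(2R,3S)-3,7,8-tris(benzyloxy)-2-[3,4-bis(benzyloxy)phenyl]chroman-5-yl}chromane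
Conditions: CuI, 3,4,7,8-tetramethyl-1,10-phenanthroline, Cs2CO3, toluene, 110 °C, argon, dilute
Reagents that add atoms: none
Why: This is an intramolecular Ullmann-type aryl etherification, the copper-catalysed route from 3-(2-halophenyl)propanols to chromans, run twice in one molecule. Cs2CO3 deprotonates each benzylic C2 hydroxyl and the alkoxide binds the phenanthroline complex of CuI (monovalent copper); the tethered C8a–Br bond then adds to copper to give an aryl alkoxide of trivalent copper, and C–O reductive elimination forms O1–C8a and returns monovalent copper. Each ring C closes as a six-membered ring by attack of the tethered oxygen on an sp2 carbon with the leaving bromide outside the ring (6-exo mode); closure onto the bromide of the other unit would need a ten-membered ring and is not expected. No stereocentre is created, because the C2–O and C3–O bonds are never broken: C2 stays R, C3 stays S, and the anti alcohol becomes the 2,3-trans ring. The step needs chemoselectivity only, and the substrate provides it: the C3 oxygen is capped as a benzyl ether and cannot compete, which rules out closure to a five-membered dihydrobenzofuran, and the two C2 hydroxyls are the only free oxygens. Dilution and exclusion of air are meant to suppress intermolecular etherification and copper-mediated oxidation of the benzylic alcohols to ketones. The electron-rich, doubly ortho-substituted bromides are the slow partners, which is the reason for the electron-rich tetramethylphenanthroline ligand and the high temperature.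

Step 16
Reactants: 23 decabenzyl ether of the target
Product: 24 target, (2R,3S)-2-(3,4-dihydroxyphenyl)-6-[(2R,3S)-2-(3,4-dihydroxyphenyl)-3,7,8-trihydroxychroman-5-yl]chroman-3,7,8-triol
Conditions: H2 (1 atm), Pd(OH)2/C, THF/MeOH, rt; filtration and concentration under argon
Reagents that add atoms: none
Why: Heterogeneous catalytic hydrogenolysis of all ten O-benzyl groups under neutral conditions; benzyl ethers are cleaved faster than the cyclic benzylic C2–O1 ether, no halogen remains to interfere, and the reaction is stopped at full debenzylation to protect the polyphenol.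

## Compound list

1 | 2-bromoisovanillin (2-bromo-3-hydroxy-4-methoxybenzaldehyde) | COc1ccc(C=O)c(Br)c1O | starting material
2 | 2-bromo-3-hydroxy-6-iodo-4-methoxybenzaldehyde | COc1cc(I)c(C=O)c(Br)c1O | intermediate
3 | 2-bromo-3-formyl-6-methoxyphenyl acetate | COc1ccc(C=O)c(Br)c1OC(C)=O | intermediate
4 | 2-bromo-3-formyl-5-iodo-6-methoxyphenyl acetate | COc1c(I)cc(C=O)c(Br)c1OC(C)=O | intermediate
5 | 2-bromo-3-formyl-6-methoxy-5-(4,4,5,5-tetramethyl-1,3,2-dioxaborolan-2-yl)phenyl acetate | COc1c(B2OC(C)(C)C(C)(C)O2)cc(C=O)c(Br)c1OC(C)=O | intermediate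
6 | 2-bromo-3-hydroxy-4-methoxy-5-(4,4,5,5-tetramethyl-1,3,2-dioxaborolan-2-yl)benzaldehyde | COc1c(B2OC(C)(C)C(C)(C)O2)cc(C=O)c(Br)c1O | intermediate (not isolated)
7 | 3,4'-dibromo-3',4-dihydroxy-2',5-dimethoxybiphenyl-2,5'-dicarbaldehyde | COc1cc(-c2cc(C=O)c(Br)c(O)c2OC)c(C=O)c(Br)c1O | intermediate
8 | 3,4'-dibromo-2',3',4,5-tetrahydroxybiphenyl-2,5'-dicarbaldehyde | Oc1cc(-c2cc(C=O)c(Br)c(O)c2O)c(C=O)c(Br)c1O | intermediate
9 | 2',3',4,5-tetrakis(benzyloxy)-3,4'-dibromobiphenyl-2,5'-dicarbaldehyde | O=Cc1cc(-c2cc(OCc9ccccc9)c(OCc9ccccc9)c(Br)c2C=O)c(OCc9ccccc9)c(OCc9ccccc9)c1Br | intermediate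
10 | [2',3',4,5-tetrakis(benzyloxy)-3,4'-dibromobiphenyl-2,5'-diyl]dimethanol | OCc1cc(-c2cc(OCc9ccccc9)c(OCc9ccccc9)c(Br)c2CO)c(OCc9ccccc9)c(OCc9ccccc9)c1Br | intermediate
11 | 2',3',4,5-tetrakis(benzyloxy)-3,4'-dibromo-2,5'-bis(bromomethyl)biphenyl | BrCc1cc(-c2cc(OCc9ccccc9)c(OCc9ccccc9)c(Br)c2CBr)c(OCc9ccccc9)c(OCc9ccccc9)c1Br | intermediate
12 | (R)-4-benzyloxazolidin-2-one | O=C1N[C@H](Cc2ccccc2)CO1 | starting material
13 | benzyloxyacetyl chloride | O=C(Cl)COCc1ccccc1 | starting material
14 | lithium salt (N-lithio) of (R)-4-benzyloxazolidin-2-one | [Li+].O=C1[N-][C@H](Cc2ccccc2)CO1 | intermediate (not isolated)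
15 | (R)-4-benzyl-3-[2-(benzyloxy)acetyl]oxazolidin-2-one | O=C1N(C(=O)COCc2ccccc2)[C@H](Cc2ccccc2)CO1 | intermediate
16 | sodium (Z)-enolate of 15 | [Na+].[O-]/C(=C\OCc1ccccc1)N1[C@H](Cc2ccccc2)COC1=O | intermediate (not isolated)
17 | (4R,4'R)-3,3'-{[2',3',4,5-tetrakis(benzyloxy)-3,4'-dibromobiphenyl-2,5'-diyl]bis[(2S)-2-(benzyloxy)-1-oxopropane-3,1-diyl]}bis(4-benzyloxazolidin-2-one) | O=C(N1[C@H](Cc9ccccc9)COC1=O)[C@@H](OCc9ccccc9)Cc1cc(-c2cc(OCc9ccccc9)c(OCc9ccccc9)c(Br)c2C[C@H](OCc9ccccc9)C(=O)N2[C@H](Cc9ccccc9)COC2=O)c(OCc9ccccc9)c(OCc9ccccc9)c1Br | intermediate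
18 | (2S,2'S)-3,3'-[2',3',4,5-tetrakis(benzyloxy)-3,4'-dibromobiphenyl-2,5'-diyl]bis[2-(benzyloxy)-N-methoxy-N-methylpropanamide] | CON(C)C(=O)[C@@H](OCc9ccccc9)Cc1cc(-c2cc(OCc9ccccc9)c(OCc9ccccc9)c(Br)c2C[C@H](OCc9ccccc9)C(=O)N(C)OC)c(OCc9ccccc9)c(OCc9ccccc9)c1Br | intermediate
19 | 4-bromo-1,2-bis(benzyloxy)benzene | Brc1ccc(OCc2ccccc2)c(OCc2ccccc2)c1 | starting material
20 | [3,4-bis(benzyloxy)phenyl]magnesium bromide | Br[Mg]c1ccc(OCc2ccccc2)c(OCc2ccccc2)c1 | intermediate (not isolated)
21 | (2S,2'S)-3,3'-[2',3',4,5-tetrakis(benzyloxy)-3,4'-dibromobiphenyl-2,5'-diyl]bis{2-(benzyloxy)-1-[3,4-bis(benzyloxy)phenyl]propan-1-one} | O=C(c1ccc(OCc9ccccc9)c(OCc9ccccc9)c1)[C@@H](OCc9ccccc9)Cc1cc(-c2cc(OCc9ccccc9)c(OCc9ccccc9)c(Br)c2C[C@H](OCc9ccccc9)C(=O)c2ccc(OCc9ccccc9)c(OCc9ccccc9)c2)c(OCc9ccccc9)c(OCc9ccccc9)c1Br | intermediate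
22 | (1R,1'R,2S,2'S)-3,3'-[2',3',4,5-tetrakis(benzyloxy)-3,4'-dibromobiphenyl-2,5'-diyl]bis{2-(benzyloxy)-1-[3,4-bis(benzyloxy)phenyl]propan-1-ol} | c9ccccc9COc1ccc([C@@H](O)[C@@H](OCc9ccccc9)Cc2cc(-c3cc(OCc9ccccc9)c(OCc9ccccc9)c(Br)c3C[C@H](OCc9ccccc9)[C@H](O)c3ccc(OCc9ccccc9)c(OCc9ccccc9)c3)c(OCc9ccccc9)c(OCc9ccccc9)c2Br)cc1OCc9ccccc9 | intermediate
23 | (2R,3S)-3,7,8-tris(benzyloxy)-2-[3,4-bis(benzyloxy)phenyl]-6-{(2R,3S)-3,7,8-tris(benzyloxy)-2-[3,4-bis(benzyloxy)phenyl]chroman-5-yl}chromane | c9ccccc9COc1ccc([C@H]2Oc3c(cc(-c4cc(OCc9ccccc9)c(OCc9ccccc9)c5c4C[C@H](OCc9ccccc9)[C@@H](c4ccc(OCc9ccccc9)c(OCc9ccccc9)c4)O5)c(OCc9ccccc9)c3OCc9ccccc9)C[C@@H]2OCc9ccccc9)cc1OCc9ccccc9 | intermediate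
24 | (2R,3S)-2-(3,4-dihydroxyphenyl)-6-[(2R,3S)-2-(3,4-dihydroxyphenyl)-3,7,8-trihydroxychroman-5-yl]chroman-3,7,8-triol | Oc1ccc([C@H]2Oc3c(cc(-c4cc(O)c(O)c5c4C[C@H](O)[C@@H](c4ccc(O)c(O)c4)O5)c(O)c3O)C[C@@H]2O)cc1O | target

## Step count and uncertain steps

Total step count: 16. Longest linear sequence: 14 steps (steps 2, 3, 4, 5, 6, 7, 8, 9, 11, 12, 13, 14, 15, 16, from 1 to 24).

**Step 15 (key step).** The likely failure is slow oxidative addition at the hindered, electron-rich C8a–Br bonds. This would leave one ring open and give time for hydrodebromination or for oxidation of the benzylic alcohols to ketones. The fallback sets out from 22 and returns at 23, forming the other bond to O1. Palladium-catalysed hydroxylation of both aryl bromides (Pd2(dba)3, tBuXPhos, KOH, dioxane/H2O, 100 °C) should give the bis-phenol with hydroxyl on both C8a positions F1. Catalytic TsOH in CH2Cl2 then ionises each electron-rich benzylic alcohol, and the C8a phenol captures the cation to form O1–C2. Capture with ring B and the C3 benzyloxy group both equatorial should favour the 2,3-trans rings of 23, though with less stereochemical fidelity than the retentive coupling.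

**Step 3.** The ring carries a formyl group, an acetoxy group and a bromine, so substitution may be sluggish. Acid-induced loss of the acetate would hand control back to the phenol and erode regioselectivity. The fallback sets out from 1 and returns at 4, iodinating at the benzyl alcohol oxidation level where the ring is not deactivated. NaBH4 reduction of 1 gives 2-bromo-3-(hydroxymethyl)-6-methoxyphenol F2, and Ac2O/pyridine converts it into 3-(acetoxymethyl)-2-bromo-6-methoxyphenyl acetate F3. NIS with catalytic CF3CO2H in MeCN should then iodinate ortho to the methoxy group to give 3-(acetoxymethyl)-2-bromo-5-iodo-6-methoxyphenyl acetate F4. K2CO3/MeOH removes both acetates to give 2-bromo-3-(hydroxymethyl)-5-iodo-6-methoxyphenol F5, MnO2 oxidises the benzylic alcohol to 2-bromo-3-hydroxy-5-iodo-4-methoxybenzaldehyde F6, and acetylation as in step 2 gives 4.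

**Step 5.** The risk is loss of chemoselectivity: oxidative addition into a C–Br bond of either partner or of the product would lead to oligomers, and the boronate may be lost by protodeboronation. The fallback sets out from 2 and returns at 7, using a bromine-free boronate and introducing the second bromine afterwards. Isovanillin F7 is acetylated to 5-formyl-2-methoxyphenyl acetate F8, and iodination ortho to the methoxy group (NIS, CF3CO2H) gives 5-formyl-3-iodo-2-methoxyphenyl acetate F9. Borylation (B2pin2, PdCl2(dppf), KOAc) gives 5-formyl-2-methoxy-3-(4,4,5,5-tetramethyl-1,3,2-dioxaborolan-2-yl)phenyl acetate F10, and coupling with 2 under the conditions of step 5 should give 3-bromo-3',4-dihydroxy-2',5-dimethoxybiphenyl-2,5'-dicarbaldehyde F11. Bromination (Br2, NaOAc, Fe powder cat., AcOH) of the free phenol ring between its hydroxyl and formyl groups, the position at which isovanillin itself is brominated, then gives 7.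

**Step 11.** The second alkylation may be incomplete: the CH2Br of unit 2 is flanked by a bromine and the other aryl ring, and the glycolate enolate decomposes when warmed to force the reaction. The fallback sets out from 9 and returns at 18, replacing SN2 alkylation by aldol addition and deoxygenation. (S)-4-benzyloxazolidin-2-one F12 is acylated as in step 10 to (S)-4-benzyl-3-[2-(benzyloxy)acetyl]oxazolidin-2-one F13; the enantiomeric auxiliary is needed because the boron aldol uses the enolate face opposite to that of the chelated sodium enolate. Evans syn-aldol addition of two molecules of the boron enolate (Bu2BOTf, Et3N, CH2Cl2, −78 → 0 °C) to both formyl groups of 9 should give the bis[(2S,3R)-2-benzyloxy-3-hydroxy] imide F14. Ionic hydrogenation (Et3SiH, CF3CO2H, CH2Cl2, −20 °C) removes both benzylic hydroxyls through the alkoxy-stabilised cations to give the bis-imide with S at both CH(OBn) centres and the (S)-auxiliary F15, and aminolysis as in step 12 gives 18.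

**Step 16.** Hydrogenolysis may go too far and open a ring C at the benzylic C2–O1 bond, may stall before the last hindered benzyl groups are removed, or the free polyphenol may oxidise during isolation. The fallback sets out from 23 and returns at 24 without a new compound (F0). It is a non-reductive Lewis-acid debenzylation with BCl3 and pentamethylbenzene as cation scavenger in CH2Cl2 at −78 °C, followed by a methanol quench under argon.

## Further compounds

F1 | step 15 | (1R,1'R,2S,2'S)-bis-phenol: 22 with hydroxyl in place of both bromines | c9ccccc9COc1ccc([C@@H](O)[C@@H](OCc9ccccc9)Cc2cc(-c3cc(OCc9ccccc9)c(OCc9ccccc9)c(O)c3C[C@H](OCc9ccccc9)[C@H](O)c3ccc(OCc9ccccc9)c(OCc9ccccc9)c3)c(OCc9ccccc9)c(OCc9ccccc9)c2O)cc1OCc9ccccc9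
F2 | step 3 | 2-bromo-3-(hydroxymethyl)-6-methoxyphenol | COc1ccc(CO)c(Br)c1O
F3 | step 3 | 3-(acetoxymethyl)-2-bromo-6-methoxyphenyl acetate | COc1ccc(COC(C)=O)c(Br)c1OC(C)=O
F4 | step 3 | 3-(acetoxymethyl)-2-bromo-5-iodo-6-methoxyphenyl acetate | COc1c(I)cc(COC(C)=O)c(Br)c1OC(C)=O
F5 | step 3 | 2-bromo-3-(hydroxymethyl)-5-iodo-6-methoxyphenol | COc1c(I)cc(CO)c(Br)c1O
F6 | step 3 | 2-bromo-3-hydroxy-5-iodo-4-methoxybenzaldehyde | COc1c(I)cc(C=O)c(Br)c1O
F7 | step 5 | isovanillin (3-hydroxy-4-methoxybenzaldehyde) | COc1ccc(C=O)cc1O
F8 | step 5 | 5-formyl-2-methoxyphenyl acetate | COc1ccc(C=O)cc1OC(C)=O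
F9 | step 5 | 5-formyl-3-iodo-2-methoxyphenyl acetate | COc1c(I)cc(C=O)cc1OC(C)=O
F10 | step 5 | 5-formyl-2-methoxy-3-(4,4,5,5-tetramethyl-1,3,2-dioxaborolan-2-yl)phenyl acetate | COc1c(B2OC(C)(C)C(C)(C)O2)cc(C=O)cc1OC(C)=O
F11 | step 5 | 3-bromo-3',4-dihydroxy-2',5-dimethoxybiphenyl-2,5'-dicarbaldehyde | COc1cc(-c2cc(C=O)cc(O)c2OC)c(C=O)c(Br)c1O
F12 | step 11 | (S)-4-benzyloxazolidin-2-one | O=C1N[C@@H](Cc2ccccc2)CO1
F13 | step 11 | (S)-4-benzyl-3-[2-(benzyloxy)acetyl]oxazolidin-2-one | O=C1N(C(=O)COCc2ccccc2)[C@@H](Cc2ccccc2)CO1
F14 | step 11 | bis[(2S,3R)-2-(benzyloxy)-3-hydroxy] imide of (S)-4-benzyloxazolidin-2-one on the biaryl core of 9 | O=C(N1[C@@H](Cc9ccccc9)COC1=O)[C@@H](OCc9ccccc9)[C@H](O)c1cc(-c2cc(OCc9ccccc9)c(OCc9ccccc9)c(Br)c2[C@@H](O)[C@H](OCc9ccccc9)C(=O)N2[C@@H](Cc9ccccc9)COC2=O)c(OCc9ccccc9)c(OCc9ccccc9)c1Br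
F15 | step 11 | bis[(2S)-2-(benzyloxy)propanoyl] imide of (S)-4-benzyloxazolidin-2-one (17 with the enantiomeric auxiliary) | O=C(N1[C@@H](Cc9ccccc9)COC1=O)[C@@H](OCc9ccccc9)Cc1cc(-c2cc(OCc9ccccc9)c(OCc9ccccc9)c(Br)c2C[C@H](OCc9ccccc9)C(=O)N2[C@@H](Cc9ccccc9)COC2=O)c(OCc9ccccc9)c(OCc9ccccc9)c1Br
F0 | step 16 | none | none
A1 | alternative 1 | biaryl bis(trans-dioxolane) bis(N-acyloxyphthalimide) ester with methoxymethyl ethers on both C8a | O=C(ON1C(=O)c2ccccc2C1=O)[C@@H]5OC(C)(C)O[C@H]5Cc2cc(-c3cc(OCc9ccccc9)c(OCc9ccccc9)c(OCOC)c3C[C@@H]5OC(C)(C)O[C@H]5C(=O)ON3C(=O)c4ccccc4C3=O)c(OCc9ccccc9)c(OCc9ccccc9)c2OCOC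
A2 | alternative 1 | 4-iodo-1,2-bis(benzyloxy)benzene | Ic1ccc(OCc2ccccc2)c(OCc2ccccc2)c1
A3 | alternative 1 | biaryl bis[(S,S)-trans-4-aryl-5-(arylmethyl)-2,2-dimethyl-1,3-dioxolane] | c9ccccc9COc1ccc([C@@H]5OC(C)(C)O[C@H]5Cc2cc(-c3cc(OCc9ccccc9)c(OCc9ccccc9)c(OCOC)c3C[C@@H]5OC(C)(C)O[C@H]5c3ccc(OCc9ccccc9)c(OCc9ccccc9)c3)c(OCc9ccccc9)c(OCc9ccccc9)c2OCOC)cc1OCc9ccccc9
A4 | alternative 1 | (2R,3R)-tartaric acid | OC(=O)[C@H](O)[C@@H](O)C(=O)O
A5 | alternative 2 | 2',3',4,5-tetrakis(benzyloxy)-3,4'-dihydroxybiphenyl-2,5'-dicarbaldehyde | O=Cc1cc(-c2cc(OCc9ccccc9)c(OCc9ccccc9)c(O)c2C=O)c(OCc9ccccc9)c(OCc9ccccc9)c1O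
A6 | alternative 2 | (E)-3-[3,4-bis(benzyloxy)phenyl]prop-2-enal | O=C/C=C/c1ccc(OCc2ccccc2)c(OCc2ccccc2)c1
A7 | alternative 2 | biaryl bis(2-aryl-2H-chromene-3-carbaldehyde), C2 configured as in the target | c9ccccc9COc1ccc([C@H]2Oc3c(cc(-c4cc(OCc9ccccc9)c(OCc9ccccc9)c5c4C=C(C=O)[C@@H](c4ccc(OCc9ccccc9)c(OCc9ccccc9)c4)O5)c(OCc9ccccc9)c3OCc9ccccc9)C=C2C=O)cc1OCc9ccccc9
A8 | alternative 3 | 2,3-bis(benzyloxy)-4-alkenylcyclobut-2-enone carrying protected unit 1 on the inner alkene carbon and the (S,S)-trans-dioxolane side chain (ring sp3 carbon and alkene geometry not defined) | O=C1C(OCc9ccccc9)=C(OCc9ccccc9)C1C(=CC[C@@H]5OC(C)(C)O[C@H]5c6ccc(OCc9ccccc9)c(OCc9ccccc9)c6)c1cc2C[C@H](OCc9ccccc9)[C@@H](c3ccc(OCc9ccccc9)c(OCc9ccccc9)c3)Oc2c(OCc9ccccc9)c1OCc9ccccc9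
A9 | alternative 3 | biaryl phenol with free C8a hydroxyl and the acetonide side chain on C4a of unit 2 | c9ccccc9COc1ccc([C@H]2Oc3c(cc(-c4cc(OCc9ccccc9)c(OCc9ccccc9)c(O)c4C[C@@H]5OC(C)(C)O[C@H]5c6ccc(OCc9ccccc9)c(OCc9ccccc9)c6)c(OCc9ccccc9)c3OCc9ccccc9)C[C@@H]2OCc9ccccc9)cc1OCc9ccccc9
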